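## Retrosynthetic overview

1. The hydroperoxide is installed last: target 25 comes from enone 23 by a reductive hydroperoxidation in which hydride enters C3 from the convex face and the O–O group stays on the concave face.
2. Enone 23 is cut at the linker–C1 bond: B-alkyl Suzuki coupling of the vinyl-bearing left half 7 with the β-triflyloxy enone 21.
3. Rings C and D (the cis-decalin of 21) are formed together by an imidazolidinone-catalysed intramolecular Diels–Alder reaction of the achiral trienone 16; the C5 carbinol follows by methylenation and Mukaiyama hydration.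
4. Rings A and B (oxepane and cyclohexane of 7) are formed in one epoxide-opening cascade from the diepoxide made by Shi epoxidation of farnesyl acetate.
5. Order of ring formation: A then B in one flask (left branch); C and D at once (right branch); then union and hydroperoxidation.

Assumption: the enantiomer of the imidazolidinone (step 10) is taken to be the one that delivers 17, and that of the phosphoramide (step 15) the matched one; both mirror-image forms of each catalyst are equally accessible.

Locants used in names: left half, 1-benzoxepine numbering (O1, C2 gem-dimethyl, C3 carbinol, C5a angular methyl, C6 side chain, C7 tertiary carbinol, C9a). Right half, decalin numbering with C1 the alkene carbon bearing OTf or the linker, C2 (methyl), C3 (oxygenated), C4a/C8a ring fusion, C5 (tertiary carbinol), C8 (gem-dimethyl).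

## Route

Step 1
Reactants: 1 (2E,6E)-farnesyl acetate
Product: 2 (2E,6S,7S,10S)-6,7:10,11-diepoxy-3,7,11-trimethyldodec-2-en-1-yl acetate
Conditions: L-fructose-derived Shi ketone (0.6 equiv), Oxone, K2CO3, Bu4NHSO4 (cat.), aq. Na2B4O7/Na2EDTA buffer, CH3CN/CH2(OMe)2, 0 °C
Reagents that add atoms: Oxone (active component potassium peroxymonosulfate), [K+].[O-]S(=O)(=O)OO
Why: Shi asymmetric epoxidation by the chiral dioxirane formed in situ from the ketone organocatalyst: the allylic acetate deactivates the 2,3-alkene so that only the 6,7- and 10,11-alkenes react, and the spiro transition state of the L-series ketone delivers oxygen to the faces that give 6S,7S and 10S, so the first three stereocentres are set by asymmetric catalysis.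

Step 2
Reactants: 2 (2E,6S,7S,10S)-diepoxyfarnesyl acetate
Product: 5 (3S,5aS,6R,7S,9aS)-6-(hydroxymethyl)-2,2,5a,7-tetramethyldecahydro-1-benzoxepine-3,7-diol, via dioxanylium triflate 3 (not isolated), via hydroxy acetate 4 (not isolated)
Conditions: Me3SiOSO2CF3 (1.2 equiv), 2,6-di-tert-butyl-4-methylpyridine, CH2Cl2, −78 °C; aq. NaHCO3; then K2CO3, MeOH, rt
Reagents that add atoms: none
Why: Lewis-acid epoxide-opening cascade (tandem oxa- and carbacyclisation): silylation of the terminal epoxide lets the 6,7-epoxide oxygen attack its tertiary carbon (ring A), the bicyclic epoxonium ion is opened with inversion at its tertiary carbon by the 2,3-alkene through a chair transition state (ring B, trans fusion, equatorial CH2OAc, C5a and C6 set), and the tertiary cation is captured on its equatorial face by the neighbouring acetate carbonyl as a trans-fused dioxanylium ion whose hydrolysis and methanolysis leave the equatorial tertiary alcohol (C7 set).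

Step 3
Reactants: 5 triol
Product: 6 (3S,5aS,6S,7S,9aS)-3,7-dihydroxy-2,2,5a,7-tetramethyldecahydro-1-benzoxepine-6-carbaldehyde
Conditions: TEMPO (10 mol %), PhI(OAc)2 (1.1 equiv), CH2Cl2, rt
Reagents that add atoms: none
Why: Oxoammonium (TEMPO) oxidation is selective for the primary alcohol over the hindered secondary and the tertiary alcohols and does not epimerise the equatorial aldehyde.

Step 4
Reactants: 6 aldehyde
Product: 7 (3S,5aS,6S,7S,9aS)-6-ethenyl-2,2,5a,7-tetramethyldecahydro-1-benzoxepine-3,7-diol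
Conditions: Ph3PCH3Br, KN(SiMe3)2, THF, −78 → 0 °C
Reagents that add atoms: methyltriphenylphosphonium bromide, C[P+](c1ccccc1)(c1ccccc1)c1ccccc1.[Br-]
Why: Wittig methylenation with a salt-free ylide at low temperature is faster than retro-aldol cleavage or epimerisation of the β-hydroxy aldehyde, so C6 is kept.

Step 5
Reactants: 8 N-methoxy-N-methylpropanamide; 9 2-methylallylmagnesium chloride
Product: 10 5-methylhex-5-en-3-one
Conditions: THF, −78 → −20 °C; cold aq. NH4Cl
Reagents that add atoms: none
Why: Weinreb ketone synthesis: the chelated tetrahedral adduct survives until the cold buffered quench, which gives the ketone without over-addition and without moving the alkene into conjugation.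

Step 6
Reactants: 10 5-methylhex-5-en-3-one; 11 N-methoxy-N-methylacrylamide
Product: 12 N-methoxy-N,4,4-trimethyl-6-oxooctanamide
Conditions: Fe(acac)3 (30 mol %), PhSiH3 (2.5 equiv), EtOH/ethylene glycol, 60 °C
Reagents that add atoms: none
Why: Hydrogen-atom-transfer-initiated reductive olefin coupling (Giese-type radical conjugate addition): the iron hydride transfers a hydrogen atom to the 1,1-disubstituted alkene and the tertiary radical adds to the acrylamide terminus, which builds the quaternary gem-dimethyl carbon; no stereocentre is formed.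

Step 7
Reactants: 12 keto amide
Product: 14 (7E)-N-methoxy-N,4,4,7-tetramethyl-6-oxo-8-[(triisopropylsilyl)oxy]oct-7-enamide, via lithium formyl-ketone enolate 13 (not isolated)
Conditions: LiN(iPr)2 (1.05 equiv), THF, −78 °C; HCO2CH2CF3; then iPr3SiOSO2CF3, −78 → 0 °C
Reagents that add atoms: 2,2,2-trifluoroethyl formate, O=COCC(F)(F)F; triisopropylsilyl trifluoromethanesulfonate, CC(C)[Si](OS(=O)(=O)C(F)(F)F)(C(C)C)C(C)C
Why: Crossed Claisen formylation of the kinetic enolate (the less hindered ethyl CH2, not the neopentyl CH2 or the amide) followed by O-silylation of the resulting β-keto aldehyde enolate gives the thermodynamically preferred E vinylogous silyl ester.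

Step 8
Reactants: 14 vinylogous silyl ester
Product: 15 (5Z,7E)-1-[methoxy(methyl)amino]-4,4,7-trimethyl-1-oxo-8-[(triisopropylsilyl)oxy]octa-5,7-dien-6-yl trifluoromethanesulfonate
Conditions: KN(SiMe3)2, THF, −78 °C; PhN(SO2CF3)2, −78 → 0 °C; aq. NH4Cl
Reagents that add atoms: N-phenylbis(trifluoromethanesulfonimide), O=S(=O)(N(c1ccccc1)S(=O)(=O)C(F)(F)F)C(F)(F)F
Why: Enol triflate formation: the only enolisable ketone position is the neopentyl CH2, and its enolate forms with oxygen cis to the tert-alkyl group to avoid allylic strain with the alkenyl residue, which fixes the Z geometry of the new alkene that the cycloaddition needs.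

Step 9
Reactants: 15 dienyl triflate amide
Product: 16 (1E,3Z)-2,5,5-trimethyl-8-oxo-1-[(triisopropylsilyl)oxy]deca-1,3,9-trien-3-yl trifluoromethanesulfonate
Conditions: CH2=CHMgBr (2.2 equiv), THF, −78 → −30 °C; inverse quench into cold aq. NH4Cl; used at once
Reagents that add atoms: vinylmagnesium bromide, C=C[Mg]Br
Why: Weinreb ketone synthesis with a vinyl Grignard reagent; the vinyl triflate and silyl dienol ether are inert to the Grignard reagent at low temperature and the inverse acidic quench stops the freed amine from adding to the enone.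

Step 10
Reactants: 16 trienone
Product: 17 (3R,4aS,8aR)-2,8,8-trimethyl-5-oxo-3-[(triisopropylsilyl)oxy]-3,4,4a,5,6,7,8,8a-octahydronaphthalen-1-yl trifluoromethanesulfonate (cis-fused)
Conditions: cis-5-benzyl-3-methyl-2-(5-methylfuran-2-yl)imidazolidin-4-one·HClO4 (20 mol %, the enantiomer that gives the 3R,4aS,8aR adduct), EtOH/H2O 19:1, −30 °C
Reagents that add atoms: none
Why: Iminium-ion-catalysed intramolecular Diels–Alder reaction (LUMO lowering of the alkyl vinyl ketone by the chiral imidazolidinone): the tether forces the regiochemistry, the endo transition state with the iminium carbon under the diene gives the cis ring fusion and puts the silyloxy group on the same face as the tether, and the benzyl group of the catalyst shields one face of the dienophile, which sets C3, C4a and C8a.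

Step 11
Reactants: 17 bicyclic ketone
Product: 18 (3R,4aS,8aR)-2,8,8-trimethyl-5-methylidene-3-[(triisopropylsilyl)oxy]-3,4,4a,5,6,7,8,8a-octahydronaphthalen-1-yl trifluoromethanesulfonate
Conditions: Ph3PCH3Br, KN(SiMe3)2, THF, 0 °C → rt
Reagents that add atoms: methyltriphenylphosphonium bromide, C[P+](c1ccccc1)(c1ccccc1)c1ccccc1.[Br-]
Why: Wittig methylenation of the ring ketone; the cis ring fusion is kept because the trans isomer would suffer allylic strain between the C8 methyl groups and the C1 substituent.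

Step 12
Reactants: 18 exocyclic alkene
Product: 19 (3R,4aS,5S,8aR)-5-hydroxy-2,5,8,8-tetramethyl-3-[(triisopropylsilyl)oxy]-3,4,4a,5,6,7,8,8a-octahydronaphthalen-1-yl trifluoromethanesulfonate
Conditions: Co(acac)2 (20 mol %), PhSiH3, O2 (1 atm), iPrOH/THF, rt
Reagents that add atoms: dioxygen, O=O
Why: Mukaiyama hydration (hydrogen-atom transfer from a cobalt hydride to the CH2 terminus, then capture of the tertiary radical by O2 on the convex face, that of H-4a and H-8a) gives the 5S tertiary alcohol; the tetrasubstituted enol triflate is inert to hydrogen-atom transfer.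

Step 13
Reactants: 19 silyl ether
Product: 21 (4aS,5S,8aR)-5-hydroxy-2,5,8,8-tetramethyl-3-oxo-3,4,4a,5,6,7,8,8a-octahydronaphthalen-1-yl trifluoromethanesulfonate, via allylic alcohol 20 (not isolated)
Conditions: HF·pyridine, pyridine, THF, 0 °C → rt; then Dess–Martin periodinane, pyridine, CH2Cl2, rt
Reagents that add atoms: none
Why: Fluoride cleaves the silyl ether and the Dess–Martin reagent oxidises the secondary allylic alcohol to the β-triflyloxy enone while the tertiary alcohol and the vinyl triflate are untouched.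

Step 14
Reactants: 7 vinyl left half; 21 β-triflyloxy enone
Product: 23 (4aS,5S,8aR)-1-{2-[(3S,5aS,6S,7S,9aS)-3,7-dihydroxy-2,2,5a,7-tetramethyldecahydro-1-benzoxepin-6-yl]ethyl}-5-hydroxy-2,5,8,8-tetramethyl-4a,5,6,7,8,8a-hexahydronaphthalen-3(4H)-one, via alkylborane 22 (not isolated)
Conditions: 9-BBN (3 equiv), THF, rt; then aq. K3PO4, 21, Pd(dppf)Cl2 (10 mol %), AsPh3, DMF, rt → 40 °C
Reagents that add atoms: none
Why: B-alkyl Suzuki–Miyaura coupling: 9-BBN adds anti-Markovnikov to the vinyl group only and the primary alkylborane couples with the activated β-triflyloxy enone, forming the linker–C1 bond with the alkene position fixed and the free hydroxyl groups tolerated.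

Step 15
Reactants: 23 enone
Product: 25 target, via perhydrate 24 (not isolated)
Conditions: H2O2 (ca. 3 M in Et2O, 5 equiv), chiral 3,3'-bis(2,4,6-triisopropylphenyl)-1,1'-binaphthyl-2,2'-diyl N-triflylphosphoramide (10 mol %, the matched enantiomer), CH2Cl2, −40 °C; then diethyl 2,6-dimethyl-1,4-dihydropyridine-3,5-dicarboxylate (1.3 equiv), −40 → −20 °C
Reagents that add atoms: hydrogen peroxide, OO
Why: Proposed new method: organocatalytic reductive hydroperoxidation of a ketone, in which H2O2 adds reversibly to the enone carbonyl to give the perhydrate, the chiral acid ionises it by loss of water to an allyl-stabilised hydroperoxycarbenium ion paired with the chiral phosphoramide anion, and the Hantzsch ester delivers hydride to C3 (C1 is fully substituted and screened by the gem-dimethyl carbon, so 1,4-delivery is disfavoured) from the convex face of the cis-decalin, the face of H-4a and H-8a, which the matched catalyst reinforces, so the O–O group stays on the concave face as in the 3R target; the closest known reactions are Brønsted-acid-catalysed reductive amination and reductive etherification with Hantzsch esters and the Lewis-acid ionisation of peroxyketals to peroxycarbenium ions that are reduced by silanes.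

## Compound list

1 | (2E,6E)-farnesyl acetate | CC(=O)OC/C=C(\C)CC/C=C(\C)CCC=C(C)C | starting material
2 | (2E,6S,7S,10S)-6,7:10,11-diepoxy-3,7,11-trimethyldodec-2-en-1-yl acetate | CC(=O)OC/C=C(\C)CC[C@@H]1O[C@@]1(C)CC[C@@H]1OC1(C)C | intermediate
3 | trans-fused 2-methyl-1,3-dioxan-2-ylium triflate bridging the CH2–O and the C7 oxygen of the bicycle, C3 as trimethylsilyl ether (not isolated) | O1C[C@H]2[C@]3(C)CC[C@H](O[Si](C)(C)C)C(C)(C)O[C@H]3CC[C@]2(C)[O+]=C1C.[O-]S(=O)(=O)C(F)(F)F | intermediate
4 | [(3S,5aS,6R,7S,9aS)-7-hydroxy-2,2,5a,7-tetramethyl-3-(trimethylsilyloxy)decahydro-1-benzoxepin-6-yl]methyl acetate (not isolated) | CC(=O)OC[C@H]2[C@]3(C)CC[C@H](O[Si](C)(C)C)C(C)(C)O[C@H]3CC[C@]2(C)O | intermediate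
5 | (3S,5aS,6R,7S,9aS)-6-(hydroxymethyl)-2,2,5a,7-tetramethyldecahydro-1-benzoxepine-3,7-diol | OC[C@H]2[C@]3(C)CC[C@H](O)C(C)(C)O[C@H]3CC[C@]2(C)O | intermediate
6 | (3S,5aS,6S,7S,9aS)-3,7-dihydroxy-2,2,5a,7-tetramethyldecahydro-1-benzoxepine-6-carbaldehyde | O=C[C@H]2[C@]3(C)CC[C@H](O)C(C)(C)O[C@H]3CC[C@]2(C)O | intermediate
7 | (3S,5aS,6S,7S,9aS)-6-ethenyl-2,2,5a,7-tetramethyldecahydro-1-benzoxepine-3,7-diol | C=C[C@H]2[C@]3(C)CC[C@H](O)C(C)(C)O[C@H]3CC[C@]2(C)O | intermediate
8 | N-methoxy-N-methylpropanamide | CCC(=O)N(C)OC | starting material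
9 | 2-methylallylmagnesium chloride | CC(=C)C[Mg]Cl | starting material
10 | 5-methylhex-5-en-3-one | CCC(=O)CC(C)=C | intermediate
11 | N-methoxy-N-methylacrylamide | C=CC(=O)N(C)OC | starting material
12 | N-methoxy-N,4,4-trimethyl-6-oxooctanamide | CCC(=O)CC(C)(C)CCC(=O)N(C)OC | intermediate
13 | lithium (Z)-enolate of N-methoxy-N,4,4,7-tetramethyl-6,8-dioxooctanamide (not isolated) | [Li+].[O-]/C=C(/C)C(=O)CC(C)(C)CCC(=O)N(C)OC | intermediate
14 | (7E)-N-methoxy-N,4,4,7-tetramethyl-6-oxo-8-[(triisopropylsilyl)oxy]oct-7-enamide | CC(C)[Si](O/C=C(\C)C(=O)CC(C)(C)CCC(=O)N(C)OC)(C(C)C)C(C)C | intermediate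
15 | (5Z,7E)-1-[methoxy(methyl)amino]-4,4,7-trimethyl-1-oxo-8-[(triisopropylsilyl)oxy]octa-5,7-dien-6-yl trifluoromethanesulfonate | CC(C)[Si](O/C=C(\C)/C(=C/C(C)(C)CCC(=O)N(C)OC)OS(=O)(=O)C(F)(F)F)(C(C)C)C(C)C | intermediate
16 | (1E,3Z)-2,5,5-trimethyl-8-oxo-1-[(triisopropylsilyl)oxy]deca-1,3,9-trien-3-yl trifluoromethanesulfonate | CC(C)[Si](O/C=C(\C)/C(=C/C(C)(C)CCC(=O)C=C)OS(=O)(=O)C(F)(F)F)(C(C)C)C(C)C | intermediate
17 | (3R,4aS,8aR)-2,8,8-trimethyl-5-oxo-3-[(triisopropylsilyl)oxy]-3,4,4a,5,6,7,8,8a-octahydronaphthalen-1-yl trifluoromethanesulfonate (cis-fused; H-4a and H-8a on one face, OSi on the other) | CC1=C(OS(=O)(=O)C(F)(F)F)[C@@H]2[C@H](C[C@H]1O[Si](C(C)C)(C(C)C)C(C)C)C(=O)CCC2(C)C | intermediate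
18 | (3R,4aS,8aR)-2,8,8-trimethyl-5-methylidene-3-[(triisopropylsilyl)oxy]-3,4,4a,5,6,7,8,8a-octahydronaphthalen-1-yl trifluoromethanesulfonate | CC1=C(OS(=O)(=O)C(F)(F)F)[C@@H]2[C@H](C[C@H]1O[Si](C(C)C)(C(C)C)C(C)C)C(=C)CCC2(C)C | intermediate
19 | (3R,4aS,5S,8aR)-5-hydroxy-2,5,8,8-tetramethyl-3-[(triisopropylsilyl)oxy]-3,4,4a,5,6,7,8,8a-octahydronaphthalen-1-yl trifluoromethanesulfonate | CC1=C(OS(=O)(=O)C(F)(F)F)[C@@H]2[C@H](C[C@H]1O[Si](C(C)C)(C(C)C)C(C)C)[C@@](C)(O)CCC2(C)C | intermediate
20 | (3R,4aS,5S,8aR)-3,5-dihydroxy-2,5,8,8-tetramethyl-3,4,4a,5,6,7,8,8a-octahydronaphthalen-1-yl trifluoromethanesulfonate (not isolated) | CC1=C(OS(=O)(=O)C(F)(F)F)[C@@H]2[C@H](C[C@H]1O)[C@@](C)(O)CCC2(C)C | intermediate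
21 | (4aS,5S,8aR)-5-hydroxy-2,5,8,8-tetramethyl-3-oxo-3,4,4a,5,6,7,8,8a-octahydronaphthalen-1-yl trifluoromethanesulfonate | CC1=C(OS(=O)(=O)C(F)(F)F)[C@@H]2[C@H](CC1=O)[C@@](C)(O)CCC2(C)C | intermediate
22 | 9-{2-[(3S,5aS,6S,7S,9aS)-3,7-dihydroxy-2,2,5a,7-tetramethyldecahydro-1-benzoxepin-6-yl]ethyl}-9-borabicyclo[3.3.1]nonane (not isolated) | B1(CC[C@H]2[C@]3(C)CC[C@H](O)C(C)(C)O[C@H]3CC[C@]2(C)O)C2CCCC1CCC2 | intermediate
23 | (4aS,5S,8aR)-1-{2-[(3S,5aS,6S,7S,9aS)-3,7-dihydroxy-2,2,5a,7-tetramethyldecahydro-1-benzoxepin-6-yl]ethyl}-5-hydroxy-2,5,8,8-tetramethyl-4a,5,6,7,8,8a-hexahydronaphthalen-3(4H)-one | CC1=C(CC[C@H]2[C@]3(C)CC[C@H](O)C(C)(C)O[C@H]3CC[C@]2(C)O)[C@@H]2[C@H](CC1=O)[C@@](C)(O)CCC2(C)C | intermediate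
24 | C3 perhydrate of 23 (3-hydroxy-3-hydroperoxy; C3 configuration not defined; not isolated) | CC1=C(CC[C@H]2[C@]3(C)CC[C@H](O)C(C)(C)O[C@H]3CC[C@]2(C)O)[C@@H]2[C@H](CC1(O)OO)[C@@](C)(O)CCC2(C)C | intermediate
25 | (3R,4aS,5S,8aR)-3-hydroperoxy decalin linked through C1–CH2CH2 to C6 of the (3S,5aS,6S,7S,9aS)-benzoxepinediol | CC1=C(CC[C@H]2[C@]3(C)CC[C@H](O)C(C)(C)O[C@H]3CC[C@]2(C)O)[C@@H]2[C@H](C[C@H]1OO)[C@@](C)(O)CCC2(C)C | target

## Step count and risks

Total: 15 steps. Longest linear sequence: 11 steps (steps 5 to 15); the left branch (steps 1 to 4) joins at step 14.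

Most likely to fail:

**Step 15 (the proposed new reaction).** The perhydrate may form poorly from a hindered conjugated ketone; the ion could rearrange (Baeyer–Villiger or Hock type); hydride could add at C1; or the product could be over-reduced. The fallback uses known chemistry. It sets out from 23: Luche reduction (NaBH4, CeCl3·7H2O, MeOH, −78 °C; hydride from the convex face) gives the (3R)-allylic alcohol F1. Appel bromination (CBr4, PPh3, CH2Cl2, −20 °C) inverts C3 to the (3S)-allylic bromide F2. SN2 displacement with 2-methoxyprop-2-yl hydroperoxide and CsOH·H2O in DMF inverts again to the (3R)-peroxyketal F3. Aqueous acetic acid in THF releases the hydroperoxide, and the route is rejoined at 25.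

**Step 10 (asymmetric intramolecular Diels–Alder).** The thermal background reaction, slow iminium formation from a ketone, or acid lability of the silyl dienol ether may erode selectivity. The fallback gives up catalyst control and uses the left fragment as resolving partner. It sets out from 16: heating in toluene (80 °C, BHT) gives the cis adduct as a racemate, 17 together with its enantiomer F4. Steps 11 to 13 are run on the racemate, giving alongside 18, 19, 20 and 21 the enantiomeric alkene F5, the enantiomeric tertiary alcohol F6, the enantiomeric allylic alcohol F7 (not isolated) and the enantiomeric β-triflyloxy enone F8. Coupling with enantiopure 7 as in step 14 gives 23 together with the diastereomeric enone F9, which is removed by chromatography; the route is rejoined at 23.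

**Step 2 (cascade and acetate capture).** If the tertiary cation loses a proton instead of being trapped by the acetate, alkenes result. The fallback accepts this outcome. It sets out from 2: the same Lewis-acid cascade, worked up without methanolysis, gives the exocyclic alkene acetate F10 and the endocyclic alkene acetate F11. Mukaiyama hydration of the mixture (Co(acac)2, PhSiH3, O2, iPrOH) converts both into the same tertiary radical, which takes up O2 on the equatorial face. This gives 4, where the route is rejoined before the methanolysis to 5.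

Further compounds

F1 | step 15 | (3R)-allylic alcohol, the 3-hydroxy analogue of 25 | CC1=C(CC[C@H]2[C@]3(C)CC[C@H](O)C(C)(C)O[C@H]3CC[C@]2(C)O)[C@@H]2[C@H](C[C@H]1O)[C@@](C)(O)CCC2(C)C
F2 | step 15 | (3S)-allylic bromide, the 3-bromo analogue of 25 with inverted C3 | CC1=C(CC[C@H]2[C@]3(C)CC[C@H](O)C(C)(C)O[C@H]3CC[C@]2(C)O)[C@@H]2[C@H](C[C@@H]1Br)[C@@](C)(O)CCC2(C)C
F3 | step 15 | (3R)-2-methoxyprop-2-yl peroxide of 25 | CC1=C(CC[C@H]2[C@]3(C)CC[C@H](O)C(C)(C)O[C@H]3CC[C@]2(C)O)[C@@H]2[C@H](C[C@H]1OOC(C)(C)OC)[C@@](C)(O)CCC2(C)C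
F4 | step 10 | enantiomer of 17 | CC1=C(OS(=O)(=O)C(F)(F)F)[C@H]2[C@@H](C[C@@H]1O[Si](C(C)C)(C(C)C)C(C)C)C(=O)CCC2(C)C
F5 | step 10 | enantiomer of 18 | CC1=C(OS(=O)(=O)C(F)(F)F)[C@H]2[C@@H](C[C@@H]1O[Si](C(C)C)(C(C)C)C(C)C)C(=C)CCC2(C)C
F6 | step 10 | enantiomer of 19 | CC1=C(OS(=O)(=O)C(F)(F)F)[C@H]2[C@@H](C[C@@H]1O[Si](C(C)C)(C(C)C)C(C)C)[C@](C)(O)CCC2(C)C
F7 | step 10 | enantiomer of 20 | CC1=C(OS(=O)(=O)C(F)(F)F)[C@H]2[C@@H](C[C@@H]1O)[C@](C)(O)CCC2(C)C
F8 | step 10 | enantiomer of 21 | CC1=C(OS(=O)(=O)C(F)(F)F)[C@H]2[C@@H](CC1=O)[C@](C)(O)CCC2(C)C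
F9 | step 10 | diastereomer of 23 with the (4aR,5R,8aS) decalin | CC1=C(CC[C@H]2[C@]3(C)CC[C@H](O)C(C)(C)O[C@H]3CC[C@]2(C)O)[C@H]2[C@@H](CC1=O)[C@](C)(O)CCC2(C)C
F10 | step 2 | exocyclic alkene acetate, the 7-methylidene analogue of 4 with other centres as in 4 | CC(=O)OC[C@H]2[C@]3(C)CC[C@H](O[Si](C)(C)C)C(C)(C)O[C@H]3CCC2=C
F11 | step 2 | endocyclic alkene acetate, the 7,8-ene analogue of 4 with other centres as in 4 | CC(=O)OC[C@H]2[C@]3(C)CC[C@H](O[Si](C)(C)C)C(C)(C)O[C@H]3CC=C2C
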